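**Plan**

- Retrosynthesis: the dihydropyranone (O1, C2 with the methyl group, C3, C4 ketone, C5, C6 on the coumarin) is cut at C3–C2 and at C5=C6, the two carbon–carbon bonds flanking the C4 ketone. This leaves an acetone α,α′-dianion equivalent (C3–C4–C5), acetaldehyde (C2, its methyl group and O1) and a coumarin-3-carbonyl chloride (C6).
- The enabling feature is the β-alkoxy enone: C2 is the aldol position of the C4 ketone and C6 is the acyl carbon of a vinylogous ester. One ketone bis-nucleophile can therefore take both electrophiles, and O1 closes the ring by itself; a tert-butoxycarbonyl group on C5 serves as activating group and leaves as CO2 and isobutene in the same flask.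
- Further cuts: the lactone ring of the coumarin (salicylaldehyde + Meldrum's acid), then the hexasubstituted benzene ring back to 5-bromoresorcinol, (S)-propylene oxide, two methyl groups and a formyl group.
- Forward order: side chain and ring substituents (Grignard/epoxide opening, three directed ortho-metalations), coumarin lactone ring (Knoevenagel–lactonisation), dihydropyranone ring in one three-component operation, desilylation.
- Stereochemistry: the side-chain (S)-carbinol comes from (S)-propylene oxide and is never touched; C2 (R) of the pyranone is set by an (S)-BINOL/Ti(OiPr)4-catalysed vinylogous Mukaiyama aldol addition to acetaldehyde.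

Key step: step 12

Assumption: the (S)-BINOL/Ti(OiPr)4 catalyst is taken to direct the diene to the Si face of acetaldehyde, by analogy with its facial sense in allyl and enol-silane additions to aliphatic aldehydes; if the sense is opposite, (R)-BINOL is used.

**Route**

Step 1
Reactants: 1 5-bromobenzene-1,3-diol
Product: 2 1-bromo-3,5-bis(methoxymethoxy)benzene
Conditions: MOMCl, iPr2NEt, CH2Cl2, 0 °C to rt
Reagents that add atoms: chloromethyl methyl ether (COCCl)
Why: Williamson ether synthesis on both phenols should give the bis(methoxymethyl) ether, whose acetal oxygens later direct the ortho-lithiations.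

Step 2
Reactants: 2 1-bromo-3,5-bis(methoxymethoxy)benzene; 3 (S)-2-methyloxirane
Product: 5 (2S)-1-[3,5-bis(methoxymethoxy)phenyl]propan-2-ol, via arylmagnesium bromide 4 (not isolated)
Conditions: Mg, THF, reflux; then CuI (10 mol%), 3, −30 to 0 °C
Reagents that add atoms: none
Why: Copper-catalysed Grignard opening of the epoxide should occur by SN2 attack at the unsubstituted carbon, so the stereocenter of 3 is not involved and becomes the (S)-carbinol of 5.

Step 3
Reactants: 5 (2S)-1-[3,5-bis(methoxymethoxy)phenyl]propan-2-ol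
Product: 6 {[(2S)-1-[3,5-bis(methoxymethoxy)phenyl]propan-2-yl]oxy}tri(propan-2-yl)silane
Conditions: TIPSOTf, 2,6-lutidine, CH2Cl2, 0 °C
Reagents that add atoms: triisopropylsilyl trifluoromethanesulfonate (CC(C)[Si](C(C)C)(C(C)C)OS(=O)(=O)C(F)(F)F)
Why: Silylation of the secondary alcohol should give a triisopropylsilyl ether that tolerates the alkyllithium, acid and Lewis acid steps ahead.

Step 4
Reactants: 6 {[(2S)-1-[3,5-bis(methoxymethoxy)phenyl]propan-2-yl]oxy}tri(propan-2-yl)silane
Product: 8 {[(2S)-1-[3,5-bis(methoxymethoxy)-4-methylphenyl]propan-2-yl]oxy}tri(propan-2-yl)silane, via aryllithium 7 (not isolated)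
Conditions: n-BuLi, THF, 0 °C; then MeI, −78 °C to rt
Reagents that add atoms: iodomethane (CI)
Why: Directed ortho-metalation should take place between the two OMOM groups, the most acidic position through double coordination of lithium, and the aryllithium is methylated by SN2 on MeI.

Step 5
Reactants: 8 {[(2S)-1-[3,5-bis(methoxymethoxy)-4-methylphenyl]propan-2-yl]oxy}tri(propan-2-yl)silane
Product: 10 {[(2S)-1-[3,5-bis(methoxymethoxy)-2,4-dimethylphenyl]propan-2-yl]oxy}tri(propan-2-yl)silane, via aryllithium 9 (not isolated)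
Conditions: s-BuLi, TMEDA, THF, −78 °C; then MeI
Reagents that add atoms: iodomethane (CI)
Why: A second directed ortho-metalation should occur at one of the two equivalent positions ortho to an OMOM group (ring lithiation being kinetically preferred over benzylic lithiation here), followed by methylation.

Step 6
Reactants: 10 {[(2S)-1-[3,5-bis(methoxymethoxy)-2,4-dimethylphenyl]propan-2-yl]oxy}tri(propan-2-yl)silane
Product: 12 2,4-bis(methoxymethoxy)-3,5-dimethyl-6-[(2S)-2-(triisopropylsilyloxy)propyl]benzaldehyde, via aryllithium 11 (not isolated)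
Conditions: s-BuLi, TMEDA, THF, −78 °C; then DMF
Reagents that add atoms: N,N-dimethylformamide (CN(C)C=O)
Why: A third directed ortho-metalation at the last free ring position, ortho to OMOM, and Bouveault-type formylation of the aryllithium with DMF should give the hexasubstituted benzaldehyde.

Step 7
Reactants: 12 2,4-bis(methoxymethoxy)-3,5-dimethyl-6-[(2S)-2-(triisopropylsilyloxy)propyl]benzaldehyde
Product: 13 2,4-dihydroxy-3,5-dimethyl-6-[(2S)-2-(triisopropylsilyloxy)propyl]benzaldehyde
Conditions: TFA, CH2Cl2, 0 °C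
Reagents that add atoms: none
Why: Acid-catalysed acetal cleavage should free both phenols, while the hindered silyl ether is expected to survive short exposure at 0 °C.

Step 8
Reactants: 13 2,4-dihydroxy-3,5-dimethyl-6-[(2S)-2-(triisopropylsilyloxy)propyl]benzaldehyde; 14 2,2-dimethyl-1,3-dioxane-4,6-dione (Meldrum's acid)
Product: 16 7-hydroxy-6,8-dimethyl-2-oxo-5-[(2S)-2-(triisopropylsilyloxy)propyl]-2H-chromene-3-carboxylic acid, via arylidene dioxanedione 15 (not isolated)
Conditions: piperidine (cat.), AcOH (cat.), EtOH, 60 °C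
Reagents that add atoms: none
Why: Knoevenagel condensation gives arylidene 15, whose ortho phenol should attack a ring carbonyl with loss of acetone (lactonisation) to close the coumarin lactone ring and leave the 3-carboxylic acid.

Step 9
Reactants: 16 7-hydroxy-6,8-dimethyl-2-oxo-5-[(2S)-2-(triisopropylsilyloxy)propyl]-2H-chromene-3-carboxylic acid
Product: 18 7-(tert-butyldimethylsilyloxy)-6,8-dimethyl-2-oxo-5-[(2S)-2-(triisopropylsilyloxy)propyl]-2H-chromene-3-carbonyl chloride, via bis-silyl derivative 17 (not isolated)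
Conditions: TBSOTf, Et3N, CH2Cl2, 0 °C; then (COCl)2, DMF (cat.), 0 °C to rt
Reagents that add atoms: tert-butyldimethylsilyl trifluoromethanesulfonate (CC(C)(C)[Si](C)(C)OS(=O)(=O)C(F)(F)F); oxalyl chloride (O=C(Cl)C(Cl)=O)
Why: Silylation of phenol and acid gives 17, and the Vilsmeier-type chloroiminium salt from (COCl)2 and DMF should convert the silyl ester into the acid chloride under neutral conditions with loss of the silyl chloride.

Step 10
Reactants: 19 tert-butyl 3-oxobutanoate
Product: 20 tert-butyl 3-(trimethylsilyloxy)but-2-enoate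
Conditions: Me3SiCl, Et3N, hexane, rt
Reagents that add atoms: chlorotrimethylsilane (C[Si](C)(C)Cl)
Why: O-silylation of the enol form of the β-keto ester under amine base should give the enol silane.

Step 11
Reactants: 20 tert-butyl 3-(trimethylsilyloxy)but-2-enoate
Product: 22 1-tert-butoxy-1,3-bis(trimethylsilyloxy)buta-1,3-diene, via lithium dienolate 21 (not isolated)
Conditions: LiN(iPr)2, THF, −78 °C; then Me3SiCl
Reagents that add atoms: chlorotrimethylsilane (C[Si](C)(C)Cl)
Why: Kinetic deprotonation at the γ-methyl group and O-silylation of the ester dienolate should give the 1,3-bis(silyloxy)diene, a masked acetone α,α′-dianion carrying a tert-butoxycarbonyl activating group on one α-carbon.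

Step 12
Reactants: 22 1-tert-butoxy-1,3-bis(trimethylsilyloxy)buta-1,3-diene; 23 acetaldehyde; 18 7-(tert-butyldimethylsilyloxy)-6,8-dimethyl-2-oxo-5-[(2S)-2-(triisopropylsilyloxy)propyl]-2H-chromene-3-carbonyl chloride
Product: 26 7-(tert-butyldimethylsilyloxy)-6,8-dimethyl-3-[(2R)-2-methyl-4-oxo-3,4-dihydro-2H-pyran-6-yl]-5-[(2S)-2-(triisopropylsilyloxy)propyl]-2H-chromen-2-one, via enol silane 24 (not isolated), via acylated keto ester 25 (not isolated)
Conditions: Ti(OiPr)4 (10 mol%), (S)-BINOL (10 mol%), 4 Å MS, THF, −78 °C to rt; evaporate; then 18, ZnCl2, CH2Cl2, 0 °C to rt; then TFA, rt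
Reagents that add atoms: none
Why: Diene 22 acts as an acetone α,α′-dianion equivalent: in the first stage the BINOL–titanium Lewis acid activates acetaldehyde and the terminal (γ) carbon of 22 adds in a vinylogous Mukaiyama aldol reaction, which forms the C3–C2 bond and, after silyl transfer, enol silane 24; in the second stage ZnCl2 promotes C-acylation of 24 at its α-carbon by 18, which forms the C5–C6 bond (as the ketone of 25) with loss of Me3SiCl. In the third stage TFA removes the trimethylsilyl ether and the tert-butyl ester, the resulting β,β′-diketo acid loses CO2, and the freed C2 hydroxyl adds to the aroyl carbonyl in a 6-exo-trig closure followed by dehydration, which gives the C5=C6 enol ether of the dihydropyranone. The closest known reaction type is the Maitland–Japp-type multicomponent pyranone synthesis from 1,3-bis(silyloxy)dienes, built here from titanium–BINOL vinylogous aldol additions, Lewis-acid acylation of enol silanes by acid chlorides and acid cyclodehydration of δ-hydroxy-β-diketones. The C2 stereocenter is set by the catalyst alone: the BINOL ligand shields one face of the titanium-bound aldehyde so that the diene attacks the Si face and gives the (R)-carbinol, and no later stage breaks a bond at C2. The step needs γ-then-α regioselectivity, which the diene supplies (its terminal carbon is the most nucleophilic and only the α-carbon remains as an enol silane), and acylation in preference to conjugate addition at C4 of the coumarin, which the higher reactivity of the acyl chloride, the neighbouring C5 side chain and the electron-rich benzene ring should secure.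

Step 13
Reactants: 26 7-(tert-butyldimethylsilyloxy)-6,8-dimethyl-3-[(2R)-2-methyl-4-oxo-3,4-dihydro-2H-pyran-6-yl]-5-[(2S)-2-(triisopropylsilyloxy)propyl]-2H-chromen-2-one
Product: 27 7-hydroxy-5-[(2S)-2-hydroxypropyl]-6,8-dimethyl-3-[(2R)-2-methyl-4-oxo-3,4-dihydro-2H-pyran-6-yl]-2H-chromen-2-one
Conditions: HF·pyridine, THF, 0 °C to rt
Reagents that add atoms: none
Why: Fluoride-mediated cleavage of both silyl ethers under mildly acidic, non-basic conditions should leave the lactone, the enone and the C2 stereocenter (no base for a retro-oxa-Michael opening) untouched.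

**Compound list**

1 | 5-bromobenzene-1,3-diol | Oc1cc(O)cc(Br)c1 | starting material
2 | 1-bromo-3,5-bis(methoxymethoxy)benzene | COCOc1cc(Br)cc(OCOC)c1 | intermediate
3 | (S)-2-methyloxirane | C[C@H]1CO1 | starting material
4 | [3,5-bis(methoxymethoxy)phenyl]magnesium bromide | COCOc1cc(cc(OCOC)c1)[Mg]Br | intermediate
5 | (2S)-1-[3,5-bis(methoxymethoxy)phenyl]propan-2-ol | C[C@H](O)Cc1cc(OCOC)cc(OCOC)c1 | intermediate
6 | {[(2S)-1-[3,5-bis(methoxymethoxy)phenyl]propan-2-yl]oxy}tri(propan-2-yl)silane | C[C@H](O[Si](C(C)C)(C(C)C)C(C)C)Cc1cc(OCOC)cc(OCOC)c1 | intermediate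
7 | [2,6-bis(methoxymethoxy)-4-[(2S)-2-(triisopropylsilyloxy)propyl]phenyl]lithium | C[C@H](O[Si](C(C)C)(C(C)C)C(C)C)Cc1cc(OCOC)c([Li])c(OCOC)c1 | intermediate
8 | {[(2S)-1-[3,5-bis(methoxymethoxy)-4-methylphenyl]propan-2-yl]oxy}tri(propan-2-yl)silane | C[C@H](O[Si](C(C)C)(C(C)C)C(C)C)Cc1cc(OCOC)c(C)c(OCOC)c1 | intermediate
9 | [2,4-bis(methoxymethoxy)-3-methyl-6-[(2S)-2-(triisopropylsilyloxy)propyl]phenyl]lithium | C[C@H](O[Si](C(C)C)(C(C)C)C(C)C)Cc1c([Li])c(OCOC)c(C)c(OCOC)c1 | intermediate
10 | {[(2S)-1-[3,5-bis(methoxymethoxy)-2,4-dimethylphenyl]propan-2-yl]oxy}tri(propan-2-yl)silane | C[C@H](O[Si](C(C)C)(C(C)C)C(C)C)Cc1cc(OCOC)c(C)c(OCOC)c1C | intermediate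
11 | [2,4-bis(methoxymethoxy)-3,5-dimethyl-6-[(2S)-2-(triisopropylsilyloxy)propyl]phenyl]lithium | C[C@H](O[Si](C(C)C)(C(C)C)C(C)C)Cc1c([Li])c(OCOC)c(C)c(OCOC)c1C | intermediate
12 | 2,4-bis(methoxymethoxy)-3,5-dimethyl-6-[(2S)-2-(triisopropylsilyloxy)propyl]benzaldehyde | C[C@H](O[Si](C(C)C)(C(C)C)C(C)C)Cc1c(C=O)c(OCOC)c(C)c(OCOC)c1C | intermediate
13 | 2,4-dihydroxy-3,5-dimethyl-6-[(2S)-2-(triisopropylsilyloxy)propyl]benzaldehyde | C[C@H](O[Si](C(C)C)(C(C)C)C(C)C)Cc1c(C=O)c(O)c(C)c(O)c1C | intermediate
14 | 2,2-dimethyl-1,3-dioxane-4,6-dione (Meldrum's acid) | CC1(C)OC(=O)CC(=O)O1 | starting material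
15 | 5-[[2,4-dihydroxy-3,5-dimethyl-6-[(2S)-2-(triisopropylsilyloxy)propyl]phenyl]methylidene]-2,2-dimethyl-1,3-dioxane-4,6-dione | C[C@H](O[Si](C(C)C)(C(C)C)C(C)C)Cc1c(C=C2C(=O)OC(C)(C)OC2=O)c(O)c(C)c(O)c1C | intermediate
16 | 7-hydroxy-6,8-dimethyl-2-oxo-5-[(2S)-2-(triisopropylsilyloxy)propyl]-2H-chromene-3-carboxylic acid | C[C@H](O[Si](C(C)C)(C(C)C)C(C)C)Cc1c(C)c(O)c(C)c2oc(=O)c(C(=O)O)cc12 | intermediate
17 | tert-butyldimethylsilyl 7-(tert-butyldimethylsilyloxy)-6,8-dimethyl-2-oxo-5-[(2S)-2-(triisopropylsilyloxy)propyl]-2H-chromene-3-carboxylate | C[C@H](O[Si](C(C)C)(C(C)C)C(C)C)Cc1c(C)c(O[Si](C)(C)C(C)(C)C)c(C)c2oc(=O)c(C(=O)O[Si](C)(C)C(C)(C)C)cc12 | intermediate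
18 | 7-(tert-butyldimethylsilyloxy)-6,8-dimethyl-2-oxo-5-[(2S)-2-(triisopropylsilyloxy)propyl]-2H-chromene-3-carbonyl chloride | C[C@H](O[Si](C(C)C)(C(C)C)C(C)C)Cc1c(C)c(O[Si](C)(C)C(C)(C)C)c(C)c2oc(=O)c(C(Cl)=O)cc12 | intermediate
19 | tert-butyl 3-oxobutanoate | CC(=O)CC(=O)OC(C)(C)C | starting material
20 | tert-butyl 3-(trimethylsilyloxy)but-2-enoate | CC(O[Si](C)(C)C)=CC(=O)OC(C)(C)C | intermediate
21 | lithium 1-tert-butoxy-3-(trimethylsilyloxy)buta-1,3-dien-1-olate | [Li]OC(OC(C)(C)C)=CC(=C)O[Si](C)(C)C | intermediate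
22 | 1-tert-butoxy-1,3-bis(trimethylsilyloxy)buta-1,3-diene | C=C(O[Si](C)(C)C)C=C(OC(C)(C)C)O[Si](C)(C)C | intermediate
23 | acetaldehyde | CC=O | starting material
24 | tert-butyl (5R)-3,5-bis(trimethylsilyloxy)hex-2-enoate | C[C@@H](O[Si](C)(C)C)CC(O[Si](C)(C)C)=CC(=O)OC(C)(C)C | intermediate
25 | tert-butyl (5R)-2-[7-(tert-butyldimethylsilyloxy)-6,8-dimethyl-2-oxo-5-[(2S)-2-(triisopropylsilyloxy)propyl]-2H-chromene-3-carbonyl]-3-oxo-5-(trimethylsilyloxy)hexanoate (mixture of tautomers) | C[C@@H](O[Si](C)(C)C)CC(=O)C(C(=O)OC(C)(C)C)C(=O)c1cc2c(C[C@H](C)O[Si](C(C)C)(C(C)C)C(C)C)c(C)c(O[Si](C)(C)C(C)(C)C)c(C)c2oc1=O | intermediate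
26 | 7-(tert-butyldimethylsilyloxy)-6,8-dimethyl-3-[(2R)-2-methyl-4-oxo-3,4-dihydro-2H-pyran-6-yl]-5-[(2S)-2-(triisopropylsilyloxy)propyl]-2H-chromen-2-one | Cc1c(O[Si](C)(C)C(C)(C)C)c(C)c2oc(=O)c(C3=CC(=O)C[C@@H](C)O3)cc2c1C[C@H](C)O[Si](C(C)C)(C(C)C)C(C)C | intermediate
27 | 7-hydroxy-5-[(2S)-2-hydroxypropyl]-6,8-dimethyl-3-[(2R)-2-methyl-4-oxo-3,4-dihydro-2H-pyran-6-yl]-2H-chromen-2-one | Cc1c(O)c(C)c2oc(=O)c(C3=CC(=O)C[C@@H](C)O3)cc2c1C[C@H](C)O | target

**Step count and risks**

Total step count: 13. Longest linear sequence: 11 steps (steps 1 to 9, then 12 and 13); steps 10 and 11 prepare the diene on a side branch.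

Steps most likely to fail:

1. Step 12. Facial selectivity may be poor with the small, volatile aldehyde; in the second stage the silyl ether oxygen may be acylated, or the enol silane may add to C4 of the coumarin instead of the acyl chloride; silyl ethers may be partly lost in the acid stage. The fallback sets out from 18 and takes the stereocenter from the chiral pool, so the aldol stage is not needed. Commercial methyl (R)-3-hydroxybutanoate is silylated (Et3SiCl, imidazole, CH2Cl2) to methyl (3R)-3-(triethylsilyloxy)butanoate F1. Crossed Claisen condensation of F1 with the lithium enolate of tert-butyl acetate (LiN(iPr)2, THF, −78 °C) should give tert-butyl (5R)-3-oxo-5-(triethylsilyloxy)hexanoate F2. Its magnesium enolate (MgCl2, pyridine, CH2Cl2, 0 °C) is C-acylated by 18 to tert-butyl (5R)-2-[7-(tert-butyldimethylsilyloxy)-6,8-dimethyl-2-oxo-5-[(2S)-2-(triisopropylsilyloxy)propyl]-2H-chromene-3-carbonyl]-3-oxo-5-(triethylsilyloxy)hexanoate F3. TFA in CH2Cl2 then removes the triethylsilyl and tert-butyl groups and brings about decarboxylation and cyclodehydration, and the route is rejoined at 26.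

2. Step 6. Lithiation may go to a benzylic methyl group instead of the crowded last ring position. The fallback sets out from 10 and fixes the site by halogenation. N-Bromosuccinimide in MeCN at 0 °C should brominate the only free, strongly activated ring position and give {[(2S)-1-[2-bromo-3,5-bis(methoxymethoxy)-4,6-dimethylphenyl]propan-2-yl]oxy}tri(propan-2-yl)silane F4. Bromine–lithium exchange with n-BuLi in THF at −78 °C generates aryllithium 11 regiospecifically, and DMF gives 12, where the route is rejoined.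

3. Step 8. Condensation at the doubly ortho-substituted, electron-rich aldehyde may be slow while Meldrum's acid decomposes. The fallback sets out from 10 and avoids the aldehyde altogether. Aryllithium 11 (generated as in step 6) is added at −78 °C to diethyl 2-(ethoxymethylidene)propanedioate; addition–elimination of ethoxide should give diethyl 2-[[2,4-bis(methoxymethoxy)-3,5-dimethyl-6-[(2S)-2-(triisopropylsilyloxy)propyl]phenyl]methylidene]propanedioate F5. TFA in CH2Cl2 cleaves both MOM ethers and the freed ortho phenol should lactonise onto the cis ester to ethyl 7-hydroxy-6,8-dimethyl-2-oxo-5-[(2S)-2-(triisopropylsilyloxy)propyl]-2H-chromene-3-carboxylate F6. Saponification with LiOH in THF/water and acidification returns the route at 16.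

**Further compounds**

F1 | step 12 | methyl (3R)-3-(triethylsilyloxy)butanoate | C[C@@H](O[Si](CC)(CC)CC)CC(=O)OC
F2 | step 12 | tert-butyl (5R)-3-oxo-5-(triethylsilyloxy)hexanoate | C[C@@H](O[Si](CC)(CC)CC)CC(=O)CC(=O)OC(C)(C)C
F3 | step 12 | tert-butyl (5R)-2-[7-(tert-butyldimethylsilyloxy)-6,8-dimethyl-2-oxo-5-[(2S)-2-(triisopropylsilyloxy)propyl]-2H-chromene-3-carbonyl]-3-oxo-5-(triethylsilyloxy)hexanoate | C[C@@H](O[Si](CC)(CC)CC)CC(=O)C(C(=O)OC(C)(C)C)C(=O)c1cc2c(C[C@H](C)O[Si](C(C)C)(C(C)C)C(C)C)c(C)c(O[Si](C)(C)C(C)(C)C)c(C)c2oc1=O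
F4 | step 6 | {[(2S)-1-[2-bromo-3,5-bis(methoxymethoxy)-4,6-dimethylphenyl]propan-2-yl]oxy}tri(propan-2-yl)silane | C[C@H](O[Si](C(C)C)(C(C)C)C(C)C)Cc1c(Br)c(OCOC)c(C)c(OCOC)c1C
F5 | step 8 | diethyl 2-[[2,4-bis(methoxymethoxy)-3,5-dimethyl-6-[(2S)-2-(triisopropylsilyloxy)propyl]phenyl]methylidene]propanedioate | CCOC(=O)C(=Cc1c(OCOC)c(C)c(OCOC)c(C)c1C[C@H](C)O[Si](C(C)C)(C(C)C)C(C)C)C(=O)OCC
F6 | step 8 | ethyl 7-hydroxy-6,8-dimethyl-2-oxo-5-[(2S)-2-(triisopropylsilyloxy)propyl]-2H-chromene-3-carboxylate | CCOC(=O)c1cc2c(C[C@H](C)O[Si](C(C)C)(C(C)C)C(C)C)c(C)c(O)c(C)c2oc1=O
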